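**Plan**

1. Retrosynthesis: the 22 phenols are unmasked last (benzyl ethers). Ring C of the central epigallocatechin unit is then cut at C4a–C4 and at C2–C3 in one retro-[4+2], giving an O-aryl oxocarbenium fragment (epicatechin gallate already C-bonded to the future ring A) and an (E)-enol gallate on C8 of catechin gallate.
2. Enabling feature: in that ring C, O1 sits on a phloroglucinol ring A whose C4a is the only free ortho carbon (between O1 and 5-O, para to 7-O). C2 is an acetal-level carbon benzylic to the pyrogallol ring B, C3 carries the galloyloxy group, and C4 is benzylic to the 5,7,8a-trioxygenated ring A of the catechin unit. C4a=C8a–O1=C2 is therefore a cationic 2-oxadiene and C3=C4 a polarised styrene-type 2π partner.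
3. Upper fragment, forward: (−)-epicatechin, benzylation, C4 oxidation, galloylation, 4β-arylation with 3,5-bis(benzyloxy)phenol, O-alkylation to a mixed aryl methyl acetal.
4. Lower fragment, forward: (+)-catechin, benzylation, C8 bromination, galloylation, Suzuki–Miyaura installation of an (E)-vinylboron group, trifluoroborate, copper-catalysed C–O coupling to the (E)-enol gallate.
5. Union: a chiral-acid-catalysed oxa-Povarov [4+2] closes ring C of the middle unit between the two fragments; global hydrogenolysis ends the route.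
6. Stereochemistry: C2 and C3 of both outer units come from the chiral pool; the upper C4 is set by attack on the β face; the central C2, C3 and C4 are set in the cycloaddition (counter-anion-controlled face, endo galloyloxy for 2,3-cis, (E)-alkene for 3,4-trans).

Key step: step 13

Assumption: the sense of induction of the binaphthyl N-triflylphosphoramide in step 13 cannot be derived from precedent for this substrate class; the (R) acid is written, and its (S) enantiomer is to be used if that proves to be the matched partner of the two chiral fragments.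

**Route**

Step 1
Reactants: 1 (−)-epicatechin
Product: 2 5,7,3',4'-tetra-O-benzyl-(−)-epicatechin
Conditions: BnBr (4.4 equiv), K2CO3, DMF, 0 °C to rt, argon
Reagents that add atoms: benzyl bromide, BrCc1ccccc1
Why: Williamson etherification in which carbonate deprotonates only the four phenols, so the secondary 3-OH stays free and neither stereocentre is touched.

Step 2
Reactants: 2 5,7,3',4'-tetra-O-benzyl-(−)-epicatechin
Product: 3 4β-(2-ethoxyethoxy)-5,7,3',4'-tetra-O-benzylepicatechin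
Conditions: DDQ (2 equiv), 2-ethoxyethanol (5 equiv), CH2Cl2, rt
Reagents that add atoms: 2-ethoxyethanol, CCOCCO
Why: DDQ benzylic oxidation (hydride abstraction at C4, assisted by the para-oxygenated ring A) with capture of the cation by the alcohol on the β face, anti to the 2-aryl and 3-hydroxy groups, which sets the 3,4-trans C4 centre.

Step 3
Reactants: 3 4β-(2-ethoxyethoxy)-5,7,3',4'-tetra-O-benzylepicatechin; 4 3,4,5-tris(benzyloxy)benzoic acid
Product: 5 4β-(2-ethoxyethoxy)-5,7,3',4'-tetra-O-benzylepicatechin 3-O-[3,4,5-tris(benzyloxy)benzoate]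
Conditions: DCC, DMAP (cat.), CH2Cl2, 0 °C to rt
Reagents that add atoms: none
Why: Steglich esterification of the secondary 3-OH under neutral conditions that leave the acid-labile C4 ether intact and create no stereocentre.

Step 4
Reactants: 5 4β-(2-ethoxyethoxy) gallate; 6 3,5-bis(benzyloxy)phenol (4 equiv)
Product: 7 4β-[2-hydroxy-4,6-bis(benzyloxy)phenyl]-5,7,3',4'-tetra-O-benzylepicatechin 3-O-[3,4,5-tris(benzyloxy)benzoate]
Conditions: TMSOTf (0.3 equiv), CH2Cl2, −78 to −40 °C; Et3N quench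
Reagents that add atoms: none
Why: Friedel–Crafts alkylation by the C4 cation released from the 2-ethoxyethyl ether, in which the 3-O-galloyl carbonyl and the α-oriented 2-aryl group leave only the β face open (4β, 3,4-trans) and the phenol should react at the less hindered carbon flanked by OH and OBn (two of its three nucleophilic sites).

Step 5
Reactants: 8 3,4,5-tris(benzyloxy)benzaldehyde
Product: 9 3,4,5-tris(benzyloxy)benzaldehyde dimethyl acetal
Conditions: HC(OMe)3, p-toluenesulfonic acid monohydrate (cat.), MeOH, rt; NaHCO3 quench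
Reagents that add atoms: trimethyl orthoformate, COC(OC)OC
Why: acid-catalysed acetalisation driven by the orthoformate as water scavenger.

Step 6
Reactants: 9 3,4,5-tris(benzyloxy)benzaldehyde dimethyl acetal; 7 upper-fragment phenol
Product: 12 mixed aryl methyl acetal of 7, via alpha-chlorobenzyl methyl ether 10 (not isolated), via sodium phenoxide 11 (not isolated)
Conditions: (a) 9, AcCl (1.1 equiv), ZnBr2 (cat.), CH2Cl2, 0 °C to rt, concentrate; (b) 7, NaH, THF, 0 °C; (c) add 10 in THF, −20 °C to rt; filtration through basic alumina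
Reagents that add atoms: none
Why: acetal-to-α-chloro-ether exchange with acetyl chloride followed by Williamson-type O-alkylation of the phenoxide by this hard, SN1-active electrophile (as in MOM ether formation); the new acetal centre forms as a mixture of epimers, which does not matter because it becomes planar in step 13.

Step 7
Reactants: 13 (+)-catechin
Product: 14 5,7,3',4'-tetra-O-benzyl-(+)-catechin
Conditions: BnBr (4.4 equiv), K2CO3, DMF, 0 °C to rt, argon
Reagents that add atoms: benzyl bromide, BrCc1ccccc1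
Why: Williamson etherification of the four phenols only, as in step 1, with no stereocentre involved.

Step 8
Reactants: 14 5,7,3',4'-tetra-O-benzyl-(+)-catechin
Product: 15 8-bromo-5,7,3',4'-tetra-O-benzyl-(+)-catechin
Conditions: NBS (1.0 equiv), CH2Cl2, −78 °C to rt
Reagents that add atoms: N-bromosuccinimide, O=C1CCC(=O)N1Br
Why: electrophilic aromatic bromination, which in 5,7-di-O-benzyl flavans goes to C8 (activated by O1, 7-OBn and 5-OBn and less hindered than C6).

Step 9
Reactants: 15 8-bromo-5,7,3',4'-tetra-O-benzyl-(+)-catechin; 4 3,4,5-tris(benzyloxy)benzoic acid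
Product: 16 8-bromo-5,7,3',4'-tetra-O-benzyl-(+)-catechin 3-O-[3,4,5-tris(benzyloxy)benzoate]
Conditions: DCC, DMAP (cat.), CH2Cl2, 0 °C to rt
Reagents that add atoms: none
Why: Steglich esterification of the secondary 3-OH with retention of the (2R,3S) configuration.

Step 10
Reactants: 16 8-bromo catechin gallate
Product: 17 8-[(E)-2-(4,4,5,5-tetramethyl-1,3,2-dioxaborolan-2-yl)ethenyl]-5,7,3',4'-tetra-O-benzyl-(+)-catechin 3-O-[3,4,5-tris(benzyloxy)benzoate]
Conditions: (E)-1,2-bis(pinacolboryl)ethene (3 equiv), Pd(OAc)2 (5 mol %), 2-dicyclohexylphosphino-2',6'-dimethoxybiphenyl (SPhos, 10 mol %), K3PO4, toluene/H2O, 80 °C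
Reagents that add atoms: (E)-1,2-bis(4,4,5,5-tetramethyl-1,3,2-dioxaborolan-2-yl)ethene, CC1(C)OB(/C=C/B2OC(C)(C)C(C)(C)O2)OC1(C)C
Why: Suzuki–Miyaura cross-coupling in which only one C–B bond of the excess diboryl ethene is engaged, the (E) geometry being carried over from the reagent by stereoretentive transmetalation.

Step 11
Reactants: 17 (E)-alkenyl pinacolboronate
Product: 18 potassium (E)-alkenyltrifluoroborate of the catechin gallate
Conditions: KHF2 (aq., 4.5 equiv), MeOH/THF, rt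
Reagents that add atoms: potassium hydrogen difluoride, F.[F-].[K+]
Why: ligand exchange at boron with KHF2 gives the bench-stable trifluoroborate salt without touching the (E) alkene.

Step 12
Reactants: 18 potassium (E)-alkenyltrifluoroborate; 4 3,4,5-tris(benzyloxy)benzoic acid
Product: 19 8-{(E)-2-[3,4,5-tris(benzyloxy)benzoyloxy]ethenyl}-5,7,3',4'-tetra-O-benzyl-(+)-catechin 3-O-[3,4,5-tris(benzyloxy)benzoate]
Conditions: CuBr (10 mol %), DMAP (20 mol %), 4 Å MS, O2 (1 atm), MeCN/CH2Cl2, 40 °C; neutral alumina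
Reagents that add atoms: none
Why: Chan–Lam-type aerobic copper-catalysed C–O coupling of an alkenyltrifluoroborate with a carboxylic acid, which passes through an alkenylcopper carboxylate and reductive elimination with retention of the (E) geometry.

Step 13
Reactants: 12 mixed aryl methyl acetal; 19 (E)-enol gallate (1.5 equiv)
Product: 21 docosa-O-benzyl ether of the target, via aryl oxocarbenium ion 20 (not isolated)
Conditions: (R)-3,3'-bis(2,4,6-triisopropylphenyl)-1,1'-binaphthyl-2,2'-diyl N-triflylphosphoramide (10 mol %), 5 Å MS, toluene/CH2Cl2, slow addition of 12, −60 to −30 °C; Et3N quench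
Reagents that add atoms: none
Why: Proposed new method: the chiral N-triflylphosphoramide protonates the methoxy oxygen of 12 and, after loss of methanol, ion-pairs with the O-aryl oxocarbenium ion 20, a cationic 2-oxadiene (C4a=C8a–O1=C2 of the future middle unit), which adds across the C3=C4 bond of 19 in an inverse-electron-demand [4+2] cycloaddition; the closest known reaction type is the oxa-Povarov reaction of aryl oxocarbenium ions with styrenes, joined here to chiral Brønsted acid catalysis of oxocarbenium additions, and the use of a β-acyloxystyrene under catalyst control is the untested part. Bond formation should be strongly asynchronous: C3 bonds to C2 first because the charge building at C4 is delocalised into the 5,7,8a-trioxygenated ring A of the catechin unit (not onto the acyloxy carbon), and ring C then closes by attack of C4a on C4 (formal [4+2]; a 6-exo-trig Friedel–Crafts capture if the C4 cation is a discrete intermediate), rearomatisation returning the proton to the catalyst. C2 is set by the face of the (E)-oxocarbenium that the chiral phosphoramidate counter-anion leaves open, a bias that the bulky 4β-flavanyl group on C8 may reinforce or oppose. C3 follows from the endo placement of the galloyloxy group (carbonyl oxygen over the cationic O1=C2) with the large catechin-8-yl group exo, which together with the outside-oriented ring B gives 2,3-cis. C4 follows from suprafacial addition to the (E)-alkene, giving 3,4-trans, and in the stepwise limit the C3 galloyl carbonyl bridges C4 so that C4a again enters anti. The step needs chemoselectivity for the alkene over the free arene C6/C8 positions, served by the more nucleophilic trioxygenated styrene used in excess at low temperature, and regioselective closure, secured because C4a is the only free ortho carbon of the aryloxy ring and is activated by O1, 5-OBn and 7-OBn.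

Step 14
Reactants: 21 docosa-O-benzyl ether of the target
Product: 22 epicatechin 3-O-gallate-(4β→8)-epigallocatechin 3-O-gallate-(4β→8)-catechin 3-O-gallate
Conditions: H2 (1 atm), Pd(OH)2/C, THF/MeOH/H2O, rt; filtration, lyophilisation
Reagents that add atoms: none
Why: heterogeneous hydrogenolysis of the 22 benzyl aryl ethers under neutral conditions, which is expected to leave the three gallate esters, the chroman C2–O bonds and the interflavan bonds intact and touches no stereocentre.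

**Compound list**

1 | (−)-epicatechin, (2R,3R)-2-(3,4-dihydroxyphenyl)chromane-3,5,7-triol | O[C@@H]1Cc2c(O)cc(O)cc2O[C@@H]1c1ccc(O)c(O)c1 | starting material
2 | 5,7,3',4'-tetra-O-benzyl-(−)-epicatechin | O[C@@H]1Cc2c(OCc3ccccc3)cc(OCc3ccccc3)cc2O[C@@H]1c1ccc(OCc2ccccc2)c(OCc2ccccc2)c1 | intermediate
3 | 4β-(2-ethoxyethoxy)-5,7,3',4'-tetra-O-benzylepicatechin (2,3-cis, 3,4-trans) | CCOCCO[C@H]1c2c(OCc3ccccc3)cc(OCc3ccccc3)cc2O[C@H](c2ccc(OCc3ccccc3)c(OCc3ccccc3)c2)[C@@H]1O | intermediate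
4 | 3,4,5-tris(benzyloxy)benzoic acid | OC(=O)c1cc(OCc2ccccc2)c(OCc2ccccc2)c(OCc2ccccc2)c1 | starting material
5 | 4β-(2-ethoxyethoxy)-5,7,3',4'-tetra-O-benzylepicatechin 3-O-[3,4,5-tris(benzyloxy)benzoate] | CCOCCO[C@H]1c2c(OCc3ccccc3)cc(OCc3ccccc3)cc2O[C@H](c2ccc(OCc3ccccc3)c(OCc3ccccc3)c2)[C@@H]1OC(=O)c1cc(OCc2ccccc2)c(OCc2ccccc2)c(OCc2ccccc2)c1 | intermediate
6 | 3,5-bis(benzyloxy)phenol | Oc1cc(OCc2ccccc2)cc(OCc2ccccc2)c1 | starting material
7 | 4β-[2-hydroxy-4,6-bis(benzyloxy)phenyl]-5,7,3',4'-tetra-O-benzylepicatechin 3-O-[3,4,5-tris(benzyloxy)benzoate] (3,4-trans; free OH ortho to the new C–C bond) | Oc1cc(OCc2ccccc2)cc(OCc2ccccc2)c1[C@H]1c2c(OCc3ccccc3)cc(OCc3ccccc3)cc2O[C@H](c2ccc(OCc3ccccc3)c(OCc3ccccc3)c2)[C@@H]1OC(=O)c1cc(OCc2ccccc2)c(OCc2ccccc2)c(OCc2ccccc2)c1 | intermediate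
8 | 3,4,5-tris(benzyloxy)benzaldehyde | O=Cc1cc(OCc2ccccc2)c(OCc2ccccc2)c(OCc2ccccc2)c1 | starting material
9 | 3,4,5-tris(benzyloxy)benzaldehyde dimethyl acetal | COC(OC)c1cc(OCc2ccccc2)c(OCc2ccccc2)c(OCc2ccccc2)c1 | intermediate
10 | 1-[chloro(methoxy)methyl]-3,4,5-tris(benzyloxy)benzene (α-chloro ether) | COC(Cl)c1cc(OCc2ccccc2)c(OCc2ccccc2)c(OCc2ccccc2)c1 | intermediate
11 | sodium phenoxide of 7 | [Na+].[O-]c1cc(OCc2ccccc2)cc(OCc2ccccc2)c1[C@H]1c2c(OCc3ccccc3)cc(OCc3ccccc3)cc2O[C@H](c2ccc(OCc3ccccc3)c(OCc3ccccc3)c2)[C@@H]1OC(=O)c1cc(OCc2ccccc2)c(OCc2ccccc2)c(OCc2ccccc2)c1 | intermediate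
12 | mixed acetal: phenolic oxygen of 7 bonded to CH(OMe)[3,4,5-tris(benzyloxy)phenyl]; both epimers at the acetal carbon | COC(Oc1cc(OCc2ccccc2)cc(OCc2ccccc2)c1[C@H]1c2c(OCc3ccccc3)cc(OCc3ccccc3)cc2O[C@H](c2ccc(OCc3ccccc3)c(OCc3ccccc3)c2)[C@@H]1OC(=O)c1cc(OCc2ccccc2)c(OCc2ccccc2)c(OCc2ccccc2)c1)c1cc(OCc2ccccc2)c(OCc2ccccc2)c(OCc2ccccc2)c1 | intermediate
13 | (+)-catechin, (2R,3S)-2-(3,4-dihydroxyphenyl)chromane-3,5,7-triol | O[C@H]1Cc2c(O)cc(O)cc2O[C@@H]1c1ccc(O)c(O)c1 | starting material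
14 | 5,7,3',4'-tetra-O-benzyl-(+)-catechin | O[C@H]1Cc2c(OCc3ccccc3)cc(OCc3ccccc3)cc2O[C@@H]1c1ccc(OCc2ccccc2)c(OCc2ccccc2)c1 | intermediate
15 | 8-bromo-5,7,3',4'-tetra-O-benzyl-(+)-catechin | O[C@H]1Cc2c(OCc3ccccc3)cc(OCc3ccccc3)c(Br)c2O[C@@H]1c1ccc(OCc2ccccc2)c(OCc2ccccc2)c1 | intermediate
16 | 8-bromo-5,7,3',4'-tetra-O-benzyl-(+)-catechin 3-O-[3,4,5-tris(benzyloxy)benzoate] | O=C(O[C@H]1Cc2c(OCc3ccccc3)cc(OCc3ccccc3)c(Br)c2O[C@@H]1c1ccc(OCc2ccccc2)c(OCc2ccccc2)c1)c1cc(OCc2ccccc2)c(OCc2ccccc2)c(OCc2ccccc2)c1 | intermediate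
17 | 8-[(E)-2-(pinacolboryl)ethenyl]-5,7,3',4'-tetra-O-benzyl-(+)-catechin 3-O-[3,4,5-tris(benzyloxy)benzoate] | O=C(O[C@H]1Cc2c(OCc3ccccc3)cc(OCc3ccccc3)c(/C=C/B3OC(C)(C)C(C)(C)O3)c2O[C@@H]1c1ccc(OCc2ccccc2)c(OCc2ccccc2)c1)c1cc(OCc2ccccc2)c(OCc2ccccc2)c(OCc2ccccc2)c1 | intermediate
18 | potassium (E)-alkenyltrifluoroborate corresponding to 17 | [K+].O=C(O[C@H]1Cc2c(OCc3ccccc3)cc(OCc3ccccc3)c(/C=C/[B-](F)(F)F)c2O[C@@H]1c1ccc(OCc2ccccc2)c(OCc2ccccc2)c1)c1cc(OCc2ccccc2)c(OCc2ccccc2)c(OCc2ccccc2)c1 | intermediate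
19 | 8-{(E)-2-[3,4,5-tris(benzyloxy)benzoyloxy]ethenyl}-5,7,3',4'-tetra-O-benzyl-(+)-catechin 3-O-[3,4,5-tris(benzyloxy)benzoate] | O=C(O[C@H]1Cc2c(OCc3ccccc3)cc(OCc3ccccc3)c(/C=C/OC(=O)c3cc(OCc4ccccc4)c(OCc4ccccc4)c(OCc4ccccc4)c3)c2O[C@@H]1c1ccc(OCc2ccccc2)c(OCc2ccccc2)c1)c1cc(OCc2ccccc2)c(OCc2ccccc2)c(OCc2ccccc2)c1 | intermediate
20 | (E)-O-aryl oxocarbenium ion from 12 (cation; the counter-ion is the conjugate base of the catalyst) | c1(/C=[O+]/c2cc(OCc4ccccc4)cc(OCc4ccccc4)c2[C@H]2c3c(OCc4ccccc4)cc(OCc4ccccc4)cc3O[C@H](c3ccc(OCc4ccccc4)c(OCc4ccccc4)c3)[C@@H]2OC(=O)c2cc(OCc4ccccc4)c(OCc4ccccc4)c(OCc4ccccc4)c2)cc(OCc4ccccc4)c(OCc4ccccc4)c(OCc4ccccc4)c1 | intermediate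
21 | docosa-O-benzyl ether of the target: [tetra-O-benzylepicatechin 3-O-(tri-O-benzylgallate)]-(4β→8)-[penta-O-benzylepigallocatechin 3-O-(tri-O-benzylgallate)]-(4β→8)-[tetra-O-benzylcatechin 3-O-(tri-O-benzylgallate)] | O=C(O[C@@H]1[C@@H](c2c(OCc5ccccc5)cc(OCc5ccccc5)c3c2O[C@H](c2ccc(OCc5ccccc5)c(OCc5ccccc5)c2)[C@@H](OC(=O)c2cc(OCc5ccccc5)c(OCc5ccccc5)c(OCc5ccccc5)c2)C3)c2c(OCc5ccccc5)cc(OCc5ccccc5)c([C@H]3c4c(OCc5ccccc5)cc(OCc5ccccc5)cc4O[C@H](c4ccc(OCc5ccccc5)c(OCc5ccccc5)c4)[C@@H]3OC(=O)c3cc(OCc5ccccc5)c(OCc5ccccc5)c(OCc5ccccc5)c3)c2O[C@@H]1c1cc(OCc5ccccc5)c(OCc5ccccc5)c(OCc5ccccc5)c1)c1cc(OCc5ccccc5)c(OCc5ccccc5)c(OCc5ccccc5)c1 | intermediate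
22 | epicatechin 3-O-gallate-(4β→8)-epigallocatechin 3-O-gallate-(4β→8)-catechin 3-O-gallate (CNP0321910.1) | O=C(O[C@@H]1[C@@H](c2c(O)cc(O)c3c2O[C@H](c2ccc(O)c(O)c2)[C@@H](OC(=O)c2cc(O)c(O)c(O)c2)C3)c2c(O)cc(O)c([C@H]3c4c(O)cc(O)cc4O[C@H](c4ccc(O)c(O)c4)[C@@H]3OC(=O)c3cc(O)c(O)c(O)c3)c2O[C@@H]1c1cc(O)c(O)c(O)c1)c1cc(O)c(O)c(O)c1 | target
23 | (−)-epigallocatechin (enters only in the fallback to step 13) | O[C@@H]1Cc2c(O)cc(O)cc2O[C@@H]1c1cc(O)c(O)c(O)c1 | starting material

**Totals and risks**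

Total step count: 14.
Longest linear sequence: 8 steps (steps 7 to 12, then 13 and 14, from (+)-catechin).

Steps most likely to fail:

1. Step 13 (proposed new method). Possible failure processes:
   - ionisation of the acetal at the aryloxy instead of the methoxy oxygen;
   - intermolecular Friedel–Crafts capture of the oxocarbenium ion by free C6/C8 arene positions;
   - acid-induced hydrolysis or oligomerisation of the enol ester;
   - insufficient facial or endo/exo selectivity.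

   Fallback (known chemistry): iterative Lewis-acid 4→8 condensation. It sets out from 23, 14, 4 and 5 and returns at 21. Commercial (−)-epigallocatechin 23 would be benzylated (BnBr, K2CO3, DMF) to 5,7,3',4',5'-penta-O-benzylepigallocatechin F1. F1 would be oxidised at C4 (DDQ, 2-ethoxyethanol, CH2Cl2) to its 4β-(2-ethoxyethoxy) ether F2, which would be esterified with 4 (DCC, DMAP) to the 3-O-gallate F3. In parallel, 14 would be esterified with 4 to tetra-O-benzylcatechin 3-O-[3,4,5-tris(benzyloxy)benzoate] F4. TMSOTf-catalysed Friedel–Crafts condensation of F3 with excess F4 at −78 °C should give the benzylated epigallocatechin gallate-(4β→8)-catechin gallate dimer F5, 3,4-trans through galloyl participation. A second TMSOTf-catalysed condensation of F5 (nucleophile, in excess, reacting at C8 of its upper unit) with the electrophile 5 should then give 21.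

2. Step 12. Possible failure processes: protodeboronation or oxidative homocoupling of the electron-rich styryl trifluoroborate, erosion of the alkene geometry, and hydrolysis of the enol ester on isolation.

   Fallback: an alkyne route that sets out from 16 and returns at 19, bypassing steps 10 to 12. Copper-free Sonogashira coupling of 16 with ethynyltrimethylsilane (Pd(MeCN)2Cl2, 2-dicyclohexylphosphino-2',4',6'-triisopropylbiphenyl, Cs2CO3, MeCN, 80 °C) would give the 8-(trimethylsilylethynyl) compound F6. Desilylation (TBAF, AcOH, THF, 0 °C) would give the 8-ethynyl compound F7. Ruthenium-catalysed anti-Markovnikov addition of 4 ([(p-cymene)RuCl2]2, P(4-ClC6H4)3, DMAP, toluene, 60 °C) should give the (Z)-enol gallate F8. Thiyl-radical equilibration (PhSSPh cat., visible light, CH2Cl2) should then convert F8 into the less hindered (E) isomer 19.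

3. Step 4. Possible failure processes: attack of the cation at the phenol carbon between the two benzyloxy groups, giving the regioisomer with the free OH para to the new bond, and double alkylation of the phenol.

   Fallback: a blocking-group approach that sets out from 6 and 5 and returns at 7. Bromination of 6 para to the hydroxyl group (NBS, CH2Cl2, −78 °C) would give 4-bromo-3,5-bis(benzyloxy)phenol F9, in which only the two equivalent carbons ortho to OH remain free. TMSOTf-mediated condensation of F9 with 5 would give the bromo analogue of 7, the 4β-[3-bromo-6-hydroxy-2,4-bis(benzyloxy)phenyl] adduct F10. Palladium-catalysed formate hydrodebromination (Pd(OAc)2, PPh3, HCO2Na, DMF, 80 °C), which spares benzyl ethers and esters, would then give 7.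

**Further compounds**

F1 | step 13 | 5,7,3',4',5'-penta-O-benzyl-(−)-epigallocatechin | O[C@@H]1Cc2c(OCc3ccccc3)cc(OCc3ccccc3)cc2O[C@@H]1c1cc(OCc2ccccc2)c(OCc2ccccc2)c(OCc2ccccc2)c1
F2 | step 13 | 4β-(2-ethoxyethoxy)-5,7,3',4',5'-penta-O-benzylepigallocatechin | CCOCCO[C@H]1c2c(OCc3ccccc3)cc(OCc3ccccc3)cc2O[C@H](c2cc(OCc3ccccc3)c(OCc3ccccc3)c(OCc3ccccc3)c2)[C@@H]1O
F3 | step 13 | 4β-(2-ethoxyethoxy)-5,7,3',4',5'-penta-O-benzylepigallocatechin 3-O-[3,4,5-tris(benzyloxy)benzoate] | CCOCCO[C@H]1c2c(OCc3ccccc3)cc(OCc3ccccc3)cc2O[C@H](c2cc(OCc3ccccc3)c(OCc3ccccc3)c(OCc3ccccc3)c2)[C@@H]1OC(=O)c1cc(OCc2ccccc2)c(OCc2ccccc2)c(OCc2ccccc2)c1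
F4 | step 13 | 5,7,3',4'-tetra-O-benzyl-(+)-catechin 3-O-[3,4,5-tris(benzyloxy)benzoate] | O=C(O[C@H]1Cc2c(OCc3ccccc3)cc(OCc3ccccc3)cc2O[C@@H]1c1ccc(OCc2ccccc2)c(OCc2ccccc2)c1)c1cc(OCc2ccccc2)c(OCc2ccccc2)c(OCc2ccccc2)c1
F5 | step 13 | benzylated dimer [penta-O-benzylepigallocatechin 3-O-(tri-O-benzylgallate)]-(4β→8)-[tetra-O-benzylcatechin 3-O-(tri-O-benzylgallate)] | O=C(O[C@@H]1[C@@H](c2c(OCc5ccccc5)cc(OCc5ccccc5)c3c2O[C@H](c2ccc(OCc5ccccc5)c(OCc5ccccc5)c2)[C@@H](OC(=O)c2cc(OCc5ccccc5)c(OCc5ccccc5)c(OCc5ccccc5)c2)C3)c2c(OCc5ccccc5)cc(OCc5ccccc5)cc2O[C@@H]1c1cc(OCc5ccccc5)c(OCc5ccccc5)c(OCc5ccccc5)c1)c1cc(OCc5ccccc5)c(OCc5ccccc5)c(OCc5ccccc5)c1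
F6 | step 12 | 8-(trimethylsilylethynyl)-5,7,3',4'-tetra-O-benzyl-(+)-catechin 3-O-[3,4,5-tris(benzyloxy)benzoate] | O=C(O[C@H]1Cc2c(OCc3ccccc3)cc(OCc3ccccc3)c(C#C[Si](C)(C)C)c2O[C@@H]1c1ccc(OCc2ccccc2)c(OCc2ccccc2)c1)c1cc(OCc2ccccc2)c(OCc2ccccc2)c(OCc2ccccc2)c1
F7 | step 12 | 8-ethynyl-5,7,3',4'-tetra-O-benzyl-(+)-catechin 3-O-[3,4,5-tris(benzyloxy)benzoate] | O=C(O[C@H]1Cc2c(OCc3ccccc3)cc(OCc3ccccc3)c(C#C)c2O[C@@H]1c1ccc(OCc2ccccc2)c(OCc2ccccc2)c1)c1cc(OCc2ccccc2)c(OCc2ccccc2)c(OCc2ccccc2)c1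
F8 | step 12 | (Z) isomer of 19, 8-{(Z)-2-[3,4,5-tris(benzyloxy)benzoyloxy]ethenyl}-5,7,3',4'-tetra-O-benzyl-(+)-catechin 3-O-[3,4,5-tris(benzyloxy)benzoate] | O=C(O[C@H]1Cc2c(OCc3ccccc3)cc(OCc3ccccc3)c(/C=C\OC(=O)c3cc(OCc4ccccc4)c(OCc4ccccc4)c(OCc4ccccc4)c3)c2O[C@@H]1c1ccc(OCc2ccccc2)c(OCc2ccccc2)c1)c1cc(OCc2ccccc2)c(OCc2ccccc2)c(OCc2ccccc2)c1
F9 | step 4 | 4-bromo-3,5-bis(benzyloxy)phenol | Oc1cc(OCc2ccccc2)c(Br)c(OCc2ccccc2)c1
F10 | step 4 | 4β-[3-bromo-6-hydroxy-2,4-bis(benzyloxy)phenyl]-5,7,3',4'-tetra-O-benzylepicatechin 3-O-[3,4,5-tris(benzyloxy)benzoate] | Oc1cc(OCc2ccccc2)c(Br)c(OCc2ccccc2)c1[C@H]1c2c(OCc3ccccc3)cc(OCc3ccccc3)cc2O[C@H](c2ccc(OCc3ccccc3)c(OCc3ccccc3)c2)[C@@H]1OC(=O)c1cc(OCc2ccccc2)c(OCc2ccccc2)c(OCc2ccccc2)c1
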